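**Retrosynthetic overview**
1. The last operation is a global hydrogenolysis of three benzyl groups (two aryl ethers and one ester) on the fully protected keto-depside.
2. Key cut, made on the intact depside: ArCH2–C(=O). The fragments are a benzylic chloride and an unmasked octanoyl anion, octanoylzirconocene chloride, built from hept-1-ene, Cp2Zr(H)Cl and CO.
3. The depside ester comes from a 6-(chloromethyl) ring-A acid and the ring-B phenol. They are joined before any ketone exists.
4. Ring A is bought as 3,5-bis(benzyloxy)benzyl alcohol. One Vilsmeier step installs both CH2Cl and CHO, and the aldehyde is then oxidised to the acid.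
5. Ring B is the only ring formed. It comes from a Diels–Alder/aromatisation of a 1,1-dimethoxy-3-silyloxydiene with benzyl dec-2-ynoate.

Assumption: the SMILES contains no stereocentre and no stereogenic double bond. The target is therefore achiral and no stereocontrol is needed.

**Step 1**
Reactants: 1 1,1-dimethoxyethene; 2 acetyl chloride
Product: 3 4,4-dimethoxybut-3-en-2-one
Conditions: pyridine (1.2 equiv), CH2Cl2, 0 °C → rt
Reagents that add atoms: none
Why: In this McElvain-type C-acylation the N-acetylpyridinium salt acylates the electron-rich ketene acetal, and pyridine removes the doubly activated proton before chloride can demethylate the dialkoxycarbenium ion.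

**Step 2**
Reactants: 3 4,4-dimethoxybut-3-en-2-one
Product: 4 1,1-dimethoxy-3-(trimethylsilyloxy)buta-1,3-diene
Conditions: TMSCl, Et3N, ZnCl2 (cat.), toluene, 40 °C; filter, distil
Reagents that add atoms: chlorotrimethylsilane C[Si](C)(C)Cl
Why: This soft enolisation/O-silylation, the method used for Danishefsky-type dienes, can only remove a proton from the methyl group, so a single cross-conjugated silyloxydiene forms.

**Step 3**
Reactants: 5 non-1-yne; 6 benzyl chloroformate
Product: 8 benzyl dec-2-ynoate, via lithium nonynide 7 (not isolated)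
Conditions: n-BuLi, THF, −78 °C; then 6, −78 °C → rt
Reagents that add atoms: none
Why: Acylation of a lithium acetylide with a chloroformate is a standard alkynoate synthesis, because chloride leaves far faster than benzyloxide.

**Step 4**
Reactants: 4 1,1-dimethoxy-3-(trimethylsilyloxy)buta-1,3-diene; 8 benzyl dec-2-ynoate
Product: 11 benzyl 2-heptyl-4-hydroxy-6-methoxybenzoate, via Diels-Alder adduct 9 (not isolated), via aryl silyl ether 10 (not isolated)
Conditions: 4 (2 equiv), neat, sealed tube, 140 °C, 36 h; then 1 M HCl, THF, rt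
Reagents that add atoms: none
Why: In this regiospecific normal-demand Diels–Alder/aromatisation the nucleophilic CH2 terminus of the diene bonds to the heptyl-bearing β-carbon of the ynoate and the ketal carbon ends up next to the ester, so loss of MeOH and desilylation place OMe ortho and the free OH para to the ester.

**Step 5**
Reactants: 12 [3,5-bis(benzyloxy)phenyl]methanol
Product: 15 2,4-bis(benzyloxy)-6-(chloromethyl)benzaldehyde, via benzylic chloride 13 (not isolated), via aryl iminium salt 14 (not isolated)
Conditions: POCl3 (4 equiv), DMF, 0 → 75 °C; ice–water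
Reagents that add atoms: N,N-dimethylformamide CN(C)C=O; phosphoryl chloride O=P(Cl)(Cl)Cl; water O
Why: In this Vilsmeier–Haack reaction the chloroiminium salt converts the benzylic alcohol to the chloride and then formylates the doubly activated position next to CH2Cl rather than the hindered site between the two ethers, and benzyl ethers tolerate the conditions.

**Step 6**
Reactants: 15 2,4-bis(benzyloxy)-6-(chloromethyl)benzaldehyde
Product: 16 2,4-bis(benzyloxy)-6-(chloromethyl)benzoic acid
Conditions: NaClO2, H2NSO3H, THF–H2O, 0 °C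
Reagents that add atoms: sodium chlorite [Na+].[O-]Cl=O
Why: The Lindgren (Pinnick-type) chlorite oxidation is selective for CHO, and sulfamic acid both traps HOCl (no ring chlorination) and keeps the medium acidic so that the un-ionised acid does not displace its own chloride.

**Step 7**
Reactants: 16 2,4-bis(benzyloxy)-6-(chloromethyl)benzoic acid; 11 benzyl 2-heptyl-4-hydroxy-6-methoxybenzoate
Product: 18 benzyl 4-{[2,4-bis(benzyloxy)-6-(chloromethyl)benzoyl]oxy}-2-heptyl-6-methoxybenzoate, via mixed trifluoroacetic anhydride 17 (not isolated)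
Conditions: (CF3CO)2O, toluene, rt
Reagents that add atoms: none
Why: In this trifluoroacetic anhydride depside coupling the hindered, electron-rich acid is activated as the mixed anhydride/acylium ion and acylates the only free phenol without base, which spares CH2Cl, and no ketone is present yet that could give an isocoumarin.

**Step 8 (key step)**
Reactants: 19 hept-1-ene; 18 benzyl 4-{[2,4-bis(benzyloxy)-6-(chloromethyl)benzoyl]oxy}-2-heptyl-6-methoxybenzoate
Product: 22 benzyl 4-{[2,4-bis(benzyloxy)-6-(2-oxononyl)benzoyl]oxy}-2-heptyl-6-methoxybenzoate, via heptylzirconocene chloride 20 (not isolated), via octanoylzirconocene chloride 21 (not isolated)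
Conditions: 19 (2.2 equiv), Cp2Zr(H)Cl (2 equiv), CH2Cl2, rt; CO (1 atm), rt, 2 h; Ar purge, swap to toluene; 18 (1 equiv), PdCl2(PPh3)2 (5 mol %), 45 °C
Reagents that add atoms: carbon monoxide [C-]#[O+]
Why: Anti-Markovnikov Schwartz hydrozirconation and CO insertion give an acylzirconocene that acts as an unmasked octanoyl anion, and the known Pd-catalysed acylzirconocene/benzylic halide coupling (oxidative addition into C–Cl, Zr→Pd acyl transfer, reductive elimination) joins it to the electrophilic benzylic carbon under neutral conditions that leave both esters, the ethers and the new ketone untouched.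

**Step 9**
Reactants: 22 benzyl 4-{[2,4-bis(benzyloxy)-6-(2-oxononyl)benzoyl]oxy}-2-heptyl-6-methoxybenzoate
Product: 23 4-{[2,4-dihydroxy-6-(2-oxononyl)benzoyl]oxy}-2-heptyl-6-methoxybenzoic acid (CNP0406321.0)
Conditions: H2 (1 atm), 10 % Pd/C, EtOAc, rt
Reagents that add atoms: none
Why: Catalytic hydrogenolysis removes both aryl benzyl ethers and the benzyl ester at once, while the non-conjugated ketone, the aryl ester and the aryl methyl ether are inert at 1 atm and the neutral medium avoids cyclisation to the isocoumarin.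

**Compound list**
1 | 1,1-dimethoxyethene | C=C(OC)OC | starting material
2 | acetyl chloride | CC(=O)Cl | starting material
3 | 4,4-dimethoxybut-3-en-2-one | CC(=O)C=C(OC)OC | intermediate
4 | 1,1-dimethoxy-3-(trimethylsilyloxy)buta-1,3-diene | C=C(O[Si](C)(C)C)C=C(OC)OC | intermediate
5 | non-1-yne | C#CCCCCCCC | starting material
6 | benzyl chloroformate | O=C(Cl)OCc1ccccc1 | starting material
7 | lithium non-1-yn-1-ide | [Li]C#CCCCCCCC | intermediate
8 | benzyl dec-2-ynoate | CCCCCCCC#CC(=O)OCc1ccccc1 | intermediate
9 | benzyl 2-heptyl-6,6-dimethoxy-4-(trimethylsilyloxy)cyclohexa-1,4-diene-1-carboxylate | COC1(OC)C=C(O[Si](C)(C)C)CC(CCCCCCC)=C1C(=O)OCc1ccccc1 | intermediate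
10 | benzyl 2-heptyl-6-methoxy-4-(trimethylsilyloxy)benzoate | COc1cc(O[Si](C)(C)C)cc(CCCCCCC)c1C(=O)OCc1ccccc1 | intermediate
11 | benzyl 2-heptyl-4-hydroxy-6-methoxybenzoate | COc1cc(O)cc(CCCCCCC)c1C(=O)OCc1ccccc1 | intermediate
12 | [3,5-bis(benzyloxy)phenyl]methanol | OCc1cc(OCc2ccccc2)cc(OCc2ccccc2)c1 | starting material
13 | 1,3-bis(benzyloxy)-5-(chloromethyl)benzene | ClCc1cc(OCc2ccccc2)cc(OCc2ccccc2)c1 | intermediate
14 | [2,4-bis(benzyloxy)-6-(chloromethyl)benzylidene]dimethyliminium dichlorophosphate | C[N+](C)=Cc1c(CCl)cc(OCc2ccccc2)cc1OCc1ccccc1.[O-]P(=O)(Cl)Cl | intermediate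
15 | 2,4-bis(benzyloxy)-6-(chloromethyl)benzaldehyde | O=Cc1c(CCl)cc(OCc2ccccc2)cc1OCc1ccccc1 | intermediate
16 | 2,4-bis(benzyloxy)-6-(chloromethyl)benzoic acid | OC(=O)c1c(CCl)cc(OCc2ccccc2)cc1OCc1ccccc1 | intermediate
17 | 2,4-bis(benzyloxy)-6-(chloromethyl)benzoic trifluoroacetic anhydride | O=C(OC(=O)C(F)(F)F)c1c(CCl)cc(OCc2ccccc2)cc1OCc1ccccc1 | intermediate
18 | benzyl 4-{[2,4-bis(benzyloxy)-6-(chloromethyl)benzoyl]oxy}-2-heptyl-6-methoxybenzoate | ClCc1cc(OCc2ccccc2)cc(OCc2ccccc2)c1C(=O)Oc1cc(CCCCCCC)c(C(=O)OCc2ccccc2)c(OC)c1 | intermediate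
19 | hept-1-ene | C=CCCCCC | starting material
20 | chlorobis(cyclopentadienyl)(heptyl)zirconium | CCCCCCC[Zr](Cl)(C1C=CC=C1)C1C=CC=C1 | intermediate
21 | chlorobis(cyclopentadienyl)(octanoyl)zirconium | CCCCCCCC(=O)[Zr](Cl)(C1C=CC=C1)C1C=CC=C1 | intermediate
22 | benzyl 4-{[2,4-bis(benzyloxy)-6-(2-oxononyl)benzoyl]oxy}-2-heptyl-6-methoxybenzoate | CCCCCCCC(=O)Cc1cc(OCc2ccccc2)cc(OCc2ccccc2)c1C(=O)Oc1cc(CCCCCCC)c(C(=O)OCc2ccccc2)c(OC)c1 | intermediate
23 | 4-{[2,4-dihydroxy-6-(2-oxononyl)benzoyl]oxy}-2-heptyl-6-methoxybenzoic acid | CCCCCCCC(=O)Cc1cc(O)cc(O)c1C(=O)Oc1cc(CCCCCCC)c(C(=O)O)c(OC)c1 | target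

**Total step count:** 9.
**Longest linear sequence:** 6 (steps 1, 2, 4, 7, 8, 9).

**Three steps most likely to fail**

*Step 8.* Oxidative addition into the hindered benzylic chloride may be slow. The acyl–Pd species may decarbonylate, or the benzyl fragment may homocouple.
The fallback sets out from 18 and comes back at 22. It replaces the acyl–metal transfer by an SN2 alkylation of a masked carbonyl linchpin.
- TosMIC is mono-alkylated with 1-bromoheptane (Bu4NI, 30 % NaOH/CH2Cl2) to racemic 1-isocyano-1-tosyloctane F1.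
- The sodium salt of F1 (NaH, 1.0 equiv, THF–DMSO, 0 °C) displaces the chloride of 18. The 2,6-disubstituted aryl ester is too hindered to be attacked. The product is the racemic dialkylated tosyl isocyanide depside F2.
- Brief treatment with conc. HCl in THF at 0 °C → rt hydrolyses the isocyanide, expels sulfinate and releases the ketone 22. The temporary stereocentre disappears in this step.

*Step 4.* The β-alkyl ynoate is a sluggish dienophile, and the diene may decompose before it reacts.
The fallback sets out from 16 and comes back at 18. It avoids the cycloaddition and installs the methyl ether after the depside bond.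
- Purchased 5-heptylresorcinol is carboxylated with methyl magnesium carbonate (DMF, 120 °C) to 2-heptyl-4,6-dihydroxybenzoic acid F3.
- BnBr/KHCO3 in DMF alkylates only the carboxylate and gives benzyl 2-heptyl-4,6-dihydroxybenzoate F4.
- TFAA/toluene coupling with 16 acylates the unchelated 4-OH and gives the 2'-hydroxy depside chloride F5.
- Me2SO4/K2CO3 in acetone methylates the chelated hydroxyl and gives 18. Dimethyl sulfate is used rather than MeI to avoid halide exchange.

*Step 6.* Acid 16 may lactonise to the phthalide during oxidation or work-up.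
The fallback sets out from 15 and comes back at 22. It reverses the order so that a chloromethyl acid never exists.
- The acylzirconocene/Pd coupling of step 8 is run on aldehyde 15. Acylzirconocenes need a Lewis acid to add to aldehydes, so the CHO group should survive. The product is 2,4-bis(benzyloxy)-6-(2-oxononyl)benzaldehyde F6.
- Chlorite/sulfamic acid oxidation gives 2,4-bis(benzyloxy)-6-(2-oxononyl)benzoic acid F7.
- TFAA/toluene coupling with 11 gives 22. Some loss to the isocoumarin is accepted in this last coupling.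

**Further compounds**
F1 | step 8 | 1-isocyano-1-tosyloctane (racemic) | CCCCCCCC([N+]#[C-])S(=O)(=O)c1ccc(C)cc1
F2 | step 8 | benzyl 4-{[2,4-bis(benzyloxy)-6-(2-isocyano-2-tosylnonyl)benzoyl]oxy}-2-heptyl-6-methoxybenzoate (racemic) | CCCCCCCC([N+]#[C-])(Cc1cc(OCc2ccccc2)cc(OCc2ccccc2)c1C(=O)Oc1cc(CCCCCCC)c(C(=O)OCc2ccccc2)c(OC)c1)S(=O)(=O)c1ccc(C)cc1
F3 | step 4 | 2-heptyl-4,6-dihydroxybenzoic acid | CCCCCCCc1cc(O)cc(O)c1C(=O)O
F4 | step 4 | benzyl 2-heptyl-4,6-dihydroxybenzoate | CCCCCCCc1cc(O)cc(O)c1C(=O)OCc1ccccc1
F5 | step 4 | benzyl 4-{[2,4-bis(benzyloxy)-6-(chloromethyl)benzoyl]oxy}-2-heptyl-6-hydroxybenzoate | ClCc1cc(OCc2ccccc2)cc(OCc2ccccc2)c1C(=O)Oc1cc(CCCCCCC)c(C(=O)OCc2ccccc2)c(O)c1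
F6 | step 6 | 2,4-bis(benzyloxy)-6-(2-oxononyl)benzaldehyde | CCCCCCCC(=O)Cc1cc(OCc2ccccc2)cc(OCc2ccccc2)c1C=O
F7 | step 6 | 2,4-bis(benzyloxy)-6-(2-oxononyl)benzoic acid | CCCCCCCC(=O)Cc1cc(OCc2ccccc2)cc(OCc2ccccc2)c1C(=O)O
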